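## Structural features

The target is a (2S)-flavanone: ring A is fused to the dihydropyranone ring C, and C2 carries a para-substituted phenyl ring B whose para oxygen is a prenyl ether. Ring A is pentasubstituted: C4a holds the C4 ketone, C5 and C7 hold free hydroxyls, C8 holds a C-linked prenyl group and C8a holds the ring oxygen O1, so C6 is the only C–H. C2 is the only stereocentre and has no stereogenic neighbour. It is benzylic and β to the C4 carbonyl, so it can be lost by reversible retro-oxa-Michael opening to the 2'-hydroxychalcone under base, or by ionisation under acid. The fragile groups are the two trisubstituted alkenes, the acid-labile aryl prenyl ether of ring B, the C8 prenyl group (which cyclises onto the C7 hydroxyl under acid or with electrophiles) and the oxidation-prone phloroglucinol-type phenols. The real difficulty is regiochemical and sits in ring A: the prenyl group must be on C8 and not on C6 or on oxygen, and of the three ring A oxygens exactly the one on C8a must become the ring ether. The second difficulty is to set C2 without strong acid, strong base, hydrogenation or hard Lewis acids. The key step exploits the contiguous triad O–C8a, prenyl–C8, O–C7 together with the meta oxygen on C5: this 1,3,5-trioxygenated, 2-alkylated benzene is the sum of a four-carbon 3-silyloxycyclobutenone (C8a, C4a, C5, C6) and a two-carbon silyl ynol ether (C8, C7).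

## Logic of the disconnections

26 ⇒ 25. The two O–Si bonds on the C5 and C7 oxygens are cut last. Silyl ethers are chosen because acid-labile or hydrogenolysable groups are excluded by the prenyl units. The gain is that the base- and oxidation-sensitive phenols stay masked throughout. The demand is a non-basic, non-acidic fluoride deprotection that leaves C2 untouched.

25 ⇒ 18 + 24. The C2–C1' bond to ring B is cut. C2 becomes the β-carbon of an enone once C2=C3 unsaturation is written into ring C, so the stereocentre can be set by a catalyst-controlled conjugate arylation at the very end. The gain is convergence and an achiral, flat precursor. The demand is delivery of the aryl group to the C2 Re face of an electron-rich chromone under neutral conditions.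

18 ⇒ 16 ⇒ 15. The O1–C2 bond and then the C3–C4 bond are cut, and C4 is taken back to the aldehyde oxidation level. Ring C is thereby reduced to a single formyl carbon plus a two-carbon acetylide. The demand is that the C8a hydroxyl is the only free phenol, so that oxa-Michael closure of the ynone derived from 16 can take only one course, and that the silyl ethers survive a Grignard addition and an oxidation.

15 ⇒ 13. The C4–C4a bond is cut. 13 has a single C–H ortho to its free hydroxyl, so a phenoxide-directed formylation can only go to C4a. The gain is a ring A building block without any carbon substituent on C4a. The demand is strict ortho selectivity, because the C6–H para to the hydroxyl is also activated.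

13 ⇒ 3 + 8. The C8–C8a and C6–C7 bonds are cut, with the pericyclic reorganisation that breaks and re-forms C4a–C8a. This removes ring A altogether and replaces the substitution problem by the polarity of two small partners: the carbonyl carbon of 3 becomes C8a and its free hydroxyl, and the ynol ether 8 supplies C8 with the prenyl group and C7 with its oxygen already silylated. The demand is a regioselective ketene [2+2] cycloaddition and a thermal cascade that the prenyl alkene and both silyl ethers tolerate.

8 ⇒ 5 ⇒ 4. The C1–C2 bond of the alkyne and the O–Si bond are cut, then the ester O–C bond. A one-carbon homologation of the ester through its ynolate gives the ynol ether from a five-carbon acid that already contains the prenyl unit. The demand is carbonyl addition in preference to enolisation of a β,γ-unsaturated ester, and an esterification that avoids acid.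

3 ⇒ 2 ⇒ 1. The O–Si bond is cut, then the O–ethyl bond. The symmetric enolised dione 2 can give only one enol silyl ether. The demand is a bulky silyl group and handling without water.

24 ⇒ 21 ⇒ 19 + 20. The C–B bond is cut, then the O–prenyl bond. Ring B with its prenyl ether comes from two commodity chemicals. The demand is a borylation whose work-up is mild enough for the allylic ether.

## Other disconnections considered

Alternative 1: The cut is O1–C8a. In the forward direction the C2 hydroxyl of bromo diol A2 would displace the C8a bromide under monovalent copper catalysis with a phenanthroline ligand and a carbonate base, to give flavan-4-ol A1.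
- In favour: the C2–O bond is never broken, so a stereocentre set earlier by a reliable asymmetric carbonyl reduction or aldol is carried through unchanged. Only the six-membered closure is possible, because the C4 hydroxyl could close only a four-membered ring.
- Against: A2 needs ring A with a bromide on C8a flanked by the prenyl group and the side chain. That is a harder regiochemical problem than the one the benzannulation solves, and oxidative addition at so hindered and electron-rich a bromide needs forcing conditions. C4 must then be oxidised, and the acetal protecting groups removed with acid, which endangers the C8 prenyl group once the C7 hydroxyl is free.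
- Comparison: on stereochemical security of C2 this plan is the equal or the better of the chosen one, since it needs no enantioselective bond formation on the heterocycle. On structure it is weaker, because it makes two stereocentres to keep one. On mechanism it replaces a catalyst-free pericyclic cascade by a metal-mediated coupling at the most hindered carbon. On step economy it is longer (diol assembly, oxidation, deprotection).

Alternative 2: The cut is C2–C3. Diazo ketone A4 would give a rhodium carbenoid at C3 under a chiral dirhodium tetracarboxylate; insertion into a benzylic O–CH2 hydrogen closes ring C and gives flavanone A3.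
- In favour: ring C and the stereocentre arise in one step, and A3 is already at the ketone oxidation level, differing from 25 only in its silyl groups. The endgame is therefore as short as the chosen one, and ring C construction is shorter than steps 7, 8 and 11 together; on these two points it is equal and better respectively.
- Against: an α-diazo ketone with an ortho alkoxy group offers the carbenoid an easier path, namely attack by the ether oxygen to an oxonium ylide followed by a [1,2]-benzyl shift. The two prenyl alkenes and ring B invite cyclopropanation and aromatic cycloaddition. Six-membered insertion is less favoured than five-membered, and the diazo ketone must be made from a doubly ortho-substituted benzoic acid with a diazoalkane.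
- Comparison: the chosen plan is mechanistically safer, because its stereo-setting step has no competing intramolecular pathway. Both plans still need a regiodefined ring A; 13 could serve this alternative after O-benzylation, but C4a acylation would be harder than the formylation used here.

Alternative 3: The cuts are C3–C4 and O1–C2. Salicylaldehyde A6, an orthoformate and styrene A7 would combine under a chiral N-triflyl phosphoramide: the aldehyde gives a 4-methoxy ortho-quinone methide that adds the styrene in an inverse-demand [4+2] to give cis-4-methoxyflavan A5.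
- In favour: this is the most convergent ring C closure. Two bonds, the ring and C2 are made in one intermolecular step from an aldehyde of the same type as 15, and the styrene comes in two steps from 4-hydroxybenzaldehyde. On bond-forming economy it is better than the chosen steps 7, 8 and 11.
- Against: the catalyst is a strong Brønsted acid acting on an aryl prenyl ether and an electron-rich styrene, which can ionise or oligomerise. The cationic intermediate is stabilised by the C5 and C7 oxygens and therefore less reactive. C4 arrives as a methyl ether, so a solvolysis and an oxidation must follow; the C4 stereocentre is made only to be destroyed, and acid may reverse the cycloaddition and erode C2.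
- Comparison: the overall step count comes out equal. The chosen plan is superior in functional-group tolerance, since its stereo-setting step runs at neutral pH. This closure does not depend on how ring A is made, so it is kept as the reserve for step 11.

Key step: step 5

Remark on protecting groups: the C5 oxygen is carried as a triisopropylsilyl ether from the cyclobutenone onward. The enol silyl ether of the cyclobutenone is a vinylogous silyl ester; with a smaller group such as tert-butyldimethylsilyl it would be hydrolytically labile and could silylate the phenol that forms beside it at 80–110 °C.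

Remark on the sense of induction: (S)-MeO-F12-BIPHEP is (S)-6,6'-dimethoxy-2,2'-bis[bis(3,4,5-trifluorophenyl)phosphino]-1,1'-biphenyl. It is assumed to leave the C2 Re face of 18 open, by analogy with the face selection of (S)-biaryl bisphosphines on cyclic enones. If a test run showed the opposite sense, the (R)-ligand would be used with no other change.

## Route

Step 1
Reactants: 1 3-ethoxycyclobut-2-en-1-one
Product: 2 3-hydroxycyclobut-2-en-1-one (enol form of cyclobutane-1,3-dione)
Conditions: 1 M HCl (aq), 0 °C → rt; freeze-dry
Reagents that add atoms: water, O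
Why: Acid hydrolysis of a vinylogous ester (conjugate addition of water, loss of ethanol); the product is a vinylogous carboxylic acid and is used fresh.

Step 2
Reactants: 2 3-hydroxycyclobut-2-en-1-one
Product: 3 3-(triisopropylsilyloxy)cyclobut-2-en-1-one
Conditions: TIPSCl, Et3N, CH2Cl2, 0 °C → rt; pentane, filtration, no aqueous work-up
Reagents that add atoms: chlorotriisopropylsilane, CC(C)[Si](Cl)(C(C)C)C(C)C
Why: O-Silylation of a vinylogous acid, the same reaction type as silyl ester formation; the dione is symmetric, so only one enol ether can form, and the bulky silyl group should allow non-aqueous isolation.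

Step 3
Reactants: 4 4-methylpent-3-enoic acid
Product: 5 ethyl 4-methylpent-3-enoate
Conditions: EtI, K2CO3, DMF, rt
Reagents that add atoms: ethyl iodide, CCI
Why: Carboxylate SN2 alkylation; base is chosen because acid-catalysed esterification would lactonise this β,γ-unsaturated acid through its tertiary cation.

Step 4
Reactants: 5 ethyl 4-methylpent-3-enoate
Product: 8 triisopropyl[(5-methylhex-4-en-1-yn-1-yl)oxy]silane, via lithium dibromoenolate 6 (not isolated), via lithium ynolate 7 (not isolated)
Conditions: CH2Br2, LiTMP (lithium 2,2,6,6-tetramethylpiperidide), THF, −78 °C; LiN(SiMe3)2; n-BuLi, −78 → 20 °C; TIPSCl, −78 → 0 °C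
Reagents that add atoms: dibromomethane, BrCBr; chlorotriisopropylsilane, CC(C)[Si](Cl)(C(C)C)C(C)C
Why: Kowalski ester homologation: LiCHBr2 adds to the ester, dibromoenolate 6 undergoes bromine–lithium exchange and 1,2-migration of the prenyl group to the carbenoid carbon to give ynolate 7, which the bulky chlorosilane silylates on oxygen. Forming LiCHBr2 in the presence of the ester at −78 °C favours carbonyl addition over enolisation.

Step 5
Reactants: 3 3-(triisopropylsilyloxy)cyclobut-2-en-1-one; 8 triisopropyl[(5-methylhex-4-en-1-yn-1-yl)oxy]silane
Product: 13 2-(3-methylbut-2-en-1-yl)-3,5-bis(triisopropylsilyloxy)phenol, via silyloxyvinylketene 9 (not isolated), via vinylcyclobutenone 10 (not isolated), via dienylketene 11 (not isolated), via cyclohexa-2,4-dienone 12 (not isolated)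
Conditions: 8 (1.3 equiv), PhMe, 80 °C then 110 °C, sealed tube, Ar
Reagents that add atoms: none
Why: Danheiser benzannulation: relief of four-ring strain drives thermal 4π electrocyclic opening of 3 to silyloxyvinylketene 9. The ketene adds ynol ether 8 in a polar [2+2] in which its electrophilic carbonyl carbon bonds to the nucleophilic, prenyl-bearing alkyne carbon (C8–C8a) and its α-carbon bonds to the oxygen-bearing alkyne carbon (C6–C7), giving 10. Reversible 4π opening of 10 gives dienylketene 11, and ring A closes by thermal disrotatory 6π electrocyclisation between the ketene carbon and the terminal methylene (C8a–C4a, the bond broken in the first opening); enolisation of 12 gives phenol 13. The closest known reaction type is the thermal benzannulation of cyclobutenones with silyloxyalkynes to resorcinol monosilyl ethers, and 3-silyloxycyclobutenones are known as the [2+2] adducts of ketenes with silyloxyalkynes, so the partner lies inside the established class. No stereocentre survives, because the sp3 carbon of 10 is lost on aromatisation. The step needs regioselectivity in the [2+2], which the polarisation of the ynol ether by its oxygen secures without a catalyst, and chemoselectivity for the alkyne over the prenyl alkene, which is a far poorer ketenophile. The slight excess of 8 and the bulky silyl groups are meant to keep the new phenol from being acylated by 9 or silylated by 3.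

Step 6
Reactants: 13 2-(3-methylbut-2-en-1-yl)-3,5-bis(triisopropylsilyloxy)phenol
Product: 15 2-hydroxy-3-(3-methylbut-2-en-1-yl)-4,6-bis(triisopropylsilyloxy)benzaldehyde, via ortho-hydroxymethylphenol 14 (not isolated)
Conditions: MgCl2, Et3N, (CH2O)n, THF, reflux; aq NH4Cl
Reagents that add atoms: formaldehyde (as paraformaldehyde), C=O
Why: Casnati–Skattebøl ortho-formylation: the magnesium phenoxide delivers formaldehyde to its own ortho carbon, and the benzylic alkoxide 14 is oxidised by a second formaldehyde through Oppenauer-type hydride transfer. C4a is the only free ortho position, the C6–H para to the phenol is not reached by the chelated mechanism, and the silyl ethers tolerate Et3N and the methanol released.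

Step 7
Reactants: 15 2-hydroxy-3-(3-methylbut-2-en-1-yl)-4,6-bis(triisopropylsilyloxy)benzaldehyde
Product: 16 2-(1-hydroxyprop-2-yn-1-yl)-6-(3-methylbut-2-en-1-yl)-3,5-bis(triisopropylsilyloxy)phenol (racemic)
Conditions: HC≡CMgBr (2.5 equiv), THF, −78 → −20 °C; aq NH4Cl
Reagents that add atoms: ethynylmagnesium bromide, C#C[Mg]Br
Why: Grignard addition to the aldehyde after the first equivalent has deprotonated the phenol; a bulky silyl group should not migrate to a magnesium alkoxide at low temperature. The new carbinol centre is formed racemic and is removed in step 8.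

Step 8
Reactants: 16 2-(1-hydroxyprop-2-yn-1-yl)-6-(3-methylbut-2-en-1-yl)-3,5-bis(triisopropylsilyloxy)phenol
Product: 18 8-(3-methylbut-2-en-1-yl)-5,7-bis(triisopropylsilyloxy)-4H-chromen-4-one, via hydroxyaryl ynone 17 (not isolated)
Conditions: MnO2, CH2Cl2, rt; filter; Et3N (cat.), rt
Reagents that add atoms: none
Why: MnO2 oxidises the benzylic propargylic alcohol selectively, and ynone 17 closes by amine-promoted 6-endo-dig oxa-Michael addition of the C8a phenol to the terminal alkyne carbon, the only conjugate position; this is an established chromone synthesis.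

Step 9
Reactants: 19 4-bromophenol; 20 1-bromo-3-methylbut-2-ene (prenyl bromide)
Product: 21 1-bromo-4-[(3-methylbut-2-en-1-yl)oxy]benzene
Conditions: K2CO3, acetone, reflux
Reagents that add atoms: none
Why: Williamson etherification: SN2 attack of the phenoxide at the primary allylic bromide gives O-alkylation at the unbranched terminus.

Step 10
Reactants: 21 1-bromo-4-[(3-methylbut-2-en-1-yl)oxy]benzene
Product: 24 {4-[(3-methylbut-2-en-1-yl)oxy]phenyl}boronic acid, via aryllithium 22 (not isolated), via lithium triisopropoxyarylborate 23 (not isolated)
Conditions: n-BuLi, THF, −78 °C; B(Oi-Pr)3, −78 °C → rt; aq NH4Cl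
Reagents that add atoms: triisopropyl borate, CC(C)OB(OC(C)C)OC(C)C; water, O
Why: Bromine–lithium exchange at −78 °C is faster than deprotonation of the allylic ether; the aryllithium is trapped by the borate, and the ate complex is hydrolysed at near-neutral pH, which the prenyl ether tolerates.

Step 11
Reactants: 18 8-(3-methylbut-2-en-1-yl)-5,7-bis(triisopropylsilyloxy)-4H-chromen-4-one; 24 {4-[(3-methylbut-2-en-1-yl)oxy]phenyl}boronic acid
Product: 25 (2S)-8-(3-methylbut-2-en-1-yl)-2-{4-[(3-methylbut-2-en-1-yl)oxy]phenyl}-5,7-bis(triisopropylsilyloxy)-2,3-dihydro-4H-chromen-4-one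
Conditions: 24 (2 equiv), [Rh(OH)((S)-MeO-F12-BIPHEP)]2 (3 mol % Rh), PhMe/H2O (10:1), 30 °C
Reagents that add atoms: none
Why: Hayashi–Miyaura asymmetric 1,4-addition, known for chromones with electron-poor biaryl bisphosphines: transmetalation gives an aryl–rhodium species, C2=C3 inserts into it, and water protonates the rhodium enolate. C2 is set by the ligand, whose (S)-biaryl axis leaves the C2 Re face of the bound chromone open and so gives the (2S) product. Base-free conditions protect the silyl ethers and prevent retro-oxa-Michael opening.

Step 12
Reactants: 25 (2S)-8-(3-methylbut-2-en-1-yl)-2-{4-[(3-methylbut-2-en-1-yl)oxy]phenyl}-5,7-bis(triisopropylsilyloxy)-2,3-dihydro-4H-chromen-4-one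
Product: 26 (2S)-5,7-dihydroxy-8-(3-methylbut-2-en-1-yl)-2-{4-[(3-methylbut-2-en-1-yl)oxy]phenyl}-2,3-dihydro-4H-chromen-4-one
Conditions: Bu4NF, AcOH (1:1), THF, 0 °C → rt
Reagents that add atoms: none
Why: Fluoride cleavage of both aryl silyl ethers; the acetic acid buffer keeps the liberated phenols protonated, so E1cB ring opening to the chalcone should not scramble C2. Nothing acidic enough to cyclise the C8 prenyl group onto the C7 hydroxyl is present.

## Compound list

1 | 3-ethoxycyclobut-2-en-1-one | CCOC1=CC(=O)C1 | starting material
2 | 3-hydroxycyclobut-2-en-1-one (enol form of cyclobutane-1,3-dione) | O=C1CC(O)=C1 | intermediate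
3 | 3-(triisopropylsilyloxy)cyclobut-2-en-1-one | O=C1CC(O[Si](C(C)C)(C(C)C)C(C)C)=C1 | intermediate
4 | 4-methylpent-3-enoic acid | CC(C)=CCC(=O)O | starting material
5 | ethyl 4-methylpent-3-enoate | CCOC(=O)CC=C(C)C | intermediate
6 | lithium 1,1-dibromo-5-methylhexa-1,4-dien-2-olate | [Li+].[O-]C(CC=C(C)C)=C(Br)Br | intermediate
7 | lithium 5-methylhex-4-en-1-yn-1-olate | [Li+].[O-]C#CCC=C(C)C | intermediate
8 | triisopropyl[(5-methylhex-4-en-1-yn-1-yl)oxy]silane | CC(C)=CCC#CO[Si](C(C)C)(C(C)C)C(C)C | intermediate
9 | 3-(triisopropylsilyloxy)buta-1,3-dien-1-one | C=C(O[Si](C(C)C)(C(C)C)C(C)C)C=C=O | intermediate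
10 | 2-(3-methylbut-2-en-1-yl)-3-(triisopropylsilyloxy)-4-[1-(triisopropylsilyloxy)ethenyl]cyclobut-2-en-1-one (racemic) | O=C1C(CC=C(C)C)=C(O[Si](C(C)C)(C(C)C)C(C)C)C1C(=C)O[Si](C(C)C)(C(C)C)C(C)C | intermediate
11 | (3E)-2-(3-methylbut-2-en-1-yl)-3,5-bis(triisopropylsilyloxy)hexa-1,3,5-trien-1-one | O=C=C(CC=C(C)C)/C(O[Si](C(C)C)(C(C)C)C(C)C)=C\C(=C)O[Si](C(C)C)(C(C)C)C(C)C | intermediate
12 | 2-(3-methylbut-2-en-1-yl)-3,5-bis(triisopropylsilyloxy)cyclohexa-2,4-dien-1-one | O=C1CC(O[Si](C(C)C)(C(C)C)C(C)C)=CC(O[Si](C(C)C)(C(C)C)C(C)C)=C1CC=C(C)C | intermediate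
13 | 2-(3-methylbut-2-en-1-yl)-3,5-bis(triisopropylsilyloxy)phenol | Oc1cc(O[Si](C(C)C)(C(C)C)C(C)C)cc(O[Si](C(C)C)(C(C)C)C(C)C)c1CC=C(C)C | intermediate
14 | 2-(hydroxymethyl)-6-(3-methylbut-2-en-1-yl)-3,5-bis(triisopropylsilyloxy)phenol (as its magnesium salt) | OCc1c(O)c(CC=C(C)C)c(O[Si](C(C)C)(C(C)C)C(C)C)cc1O[Si](C(C)C)(C(C)C)C(C)C | intermediate
15 | 2-hydroxy-3-(3-methylbut-2-en-1-yl)-4,6-bis(triisopropylsilyloxy)benzaldehyde | O=Cc1c(O)c(CC=C(C)C)c(O[Si](C(C)C)(C(C)C)C(C)C)cc1O[Si](C(C)C)(C(C)C)C(C)C | intermediate
16 | 2-(1-hydroxyprop-2-yn-1-yl)-6-(3-methylbut-2-en-1-yl)-3,5-bis(triisopropylsilyloxy)phenol (racemic) | C#CC(O)c1c(O)c(CC=C(C)C)c(O[Si](C(C)C)(C(C)C)C(C)C)cc1O[Si](C(C)C)(C(C)C)C(C)C | intermediate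
17 | 1-[2-hydroxy-3-(3-methylbut-2-en-1-yl)-4,6-bis(triisopropylsilyloxy)phenyl]prop-2-yn-1-one | C#CC(=O)c1c(O)c(CC=C(C)C)c(O[Si](C(C)C)(C(C)C)C(C)C)cc1O[Si](C(C)C)(C(C)C)C(C)C | intermediate
18 | 8-(3-methylbut-2-en-1-yl)-5,7-bis(triisopropylsilyloxy)-4H-chromen-4-one | O=c1ccoc2c(CC=C(C)C)c(O[Si](C(C)C)(C(C)C)C(C)C)cc(O[Si](C(C)C)(C(C)C)C(C)C)c12 | intermediate
19 | 4-bromophenol | Oc1ccc(Br)cc1 | starting material
20 | 1-bromo-3-methylbut-2-ene (prenyl bromide) | CC(C)=CCBr | starting material
21 | 1-bromo-4-[(3-methylbut-2-en-1-yl)oxy]benzene | CC(C)=CCOc1ccc(Br)cc1 | intermediate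
22 | {4-[(3-methylbut-2-en-1-yl)oxy]phenyl}lithium | [Li]c1ccc(OCC=C(C)C)cc1 | intermediate
23 | lithium triisopropoxy{4-[(3-methylbut-2-en-1-yl)oxy]phenyl}borate | [Li+].CC(C)O[B-](OC(C)C)(OC(C)C)c1ccc(OCC=C(C)C)cc1 | intermediate
24 | {4-[(3-methylbut-2-en-1-yl)oxy]phenyl}boronic acid | CC(C)=CCOc1ccc(B(O)O)cc1 | intermediate
25 | (2S)-8-(3-methylbut-2-en-1-yl)-2-{4-[(3-methylbut-2-en-1-yl)oxy]phenyl}-5,7-bis(triisopropylsilyloxy)-2,3-dihydro-4H-chromen-4-one | CC(C)=CCOc1ccc([C@@H]2CC(=O)c3c(O[Si](C(C)C)(C(C)C)C(C)C)cc(O[Si](C(C)C)(C(C)C)C(C)C)c(CC=C(C)C)c3O2)cc1 | intermediate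
26 | (2S)-5,7-dihydroxy-8-(3-methylbut-2-en-1-yl)-2-{4-[(3-methylbut-2-en-1-yl)oxy]phenyl}-2,3-dihydro-4H-chromen-4-one | CC(C)=CCOc1ccc([C@@H]2CC(=O)c3c(O)cc(O)c(CC=C(C)C)c3O2)cc1 | target

## Step count and least certain steps

Total step count: 12. Longest linear sequence: 8 steps (steps 1, 2, 5, 6, 7, 8, 11, 12).

Step 5 (key step). The donor-substituted cyclobutenone 3 is the least precedented compound of the route. The most likely failures are slow electrocyclic opening of 3, which prolongs heating, and during that time thermal decay of the ynol ether or capture of the vinylketene by the newly formed phenol. The fallback sets out from 20 and comes back at 13; it also covers a failure to obtain 3 in steps 1 and 2. C-Prenylation of benzene-1,3,5-triol F1 with 20 (DBU, THF, 0 °C) should give 2-(3-methylbut-2-en-1-yl)benzene-1,3,5-triol F2. Silylation with two equivalents of TIPSCl and imidazole is expected to take the unhindered hydroxyl para to the prenyl group and then one of the two symmetry-equivalent flanking hydroxyls, which can only lead to 13. This reserve trades the regiochemical certainty of the annulation for a statistical monoprenylation and a partial silylation.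

Step 4. The amide base or LiCHBr2 may enolise the β,γ-unsaturated ester (with deconjugation) in competition with addition to the carbonyl, so that the ynolate never forms. The fallback sets out from 20 and comes back at 8 through 7. Coupling of 20 with HC≡CMgBr under CuCl catalysis (monovalent copper) should give 5-methylhex-4-en-1-yne F3. Deprotonation with n-BuLi gives lithium 5-methylhex-4-en-1-yn-1-ide F4, which lithium tert-butyl peroxide (t-BuOOH, LiN(SiMe3)2, THF, −78 → 0 °C) oxidises to ynolate 7; silylation as in step 4 gives 8. No ester is involved, so enolisation cannot intervene.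

Step 11. Insertion into the donor-substituted C2=C3 bond may be slow, leaving time for protodeboronation of the electron-rich boronic acid and for 1,2-addition to the product ketone, or facial discrimination may be insufficient. The fallback sets out from 15 and 20 and comes back at 25.
- 4-Hydroxybenzaldehyde F5 is alkylated with 20 (K2CO3, acetone) to 4-[(3-methylbut-2-en-1-yl)oxy]benzaldehyde F6.
- Wittig methylenation (Ph3PCH3Br, KOt-Bu, THF) gives 1-ethenyl-4-[(3-methylbut-2-en-1-yl)oxy]benzene F7.
- 15, trimethyl orthoformate and F7 are combined under a BINOL-derived N-triflyl phosphoramide of the appropriate hand in an ortho-quinone methide [4+2], expected to give (2S,4S)-4-methoxy-8-(3-methylbut-2-en-1-yl)-2-{4-[(3-methylbut-2-en-1-yl)oxy]phenyl}-5,7-bis(triisopropylsilyloxy)chromane F8.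
- Mild solvolysis (pyridinium tosylate, aqueous acetone) gives (2S)-8-(3-methylbut-2-en-1-yl)-2-{4-[(3-methylbut-2-en-1-yl)oxy]phenyl}-5,7-bis(triisopropylsilyloxy)chroman-4-ol F9 as C4 epimers, and Dess–Martin oxidation gives 25.

Step 12. Once phenoxides are liberated, base-induced E1cB expulsion of the C8a oxygen (retro-oxa-Michael opening) may erode the C2 configuration. The fallback sets out from 18 and comes back at 26. The chromone is desilylated first (Bu4NF, AcOH, THF) to 5,7-dihydroxy-8-(3-methylbut-2-en-1-yl)-4H-chromen-4-one F10, which has no stereocentre to lose. The rhodium-catalysed arylation of step 11 is then run on F10 with 24, so the stereocentre is created last and never meets fluoride; the hydrogen-bonded C5 hydroxyl should raise the electrophilicity of the enone.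

## Further compounds

F1 | step 5 | benzene-1,3,5-triol | Oc1cc(O)cc(O)c1
F2 | step 5 | 2-(3-methylbut-2-en-1-yl)benzene-1,3,5-triol | CC(C)=CCc1c(O)cc(O)cc1O
F3 | step 4 | 5-methylhex-4-en-1-yne | C#CCC=C(C)C
F4 | step 4 | lithium 5-methylhex-4-en-1-yn-1-ide | [Li]C#CCC=C(C)C
F5 | step 11 | 4-hydroxybenzaldehyde | O=Cc1ccc(O)cc1
F6 | step 11 | 4-[(3-methylbut-2-en-1-yl)oxy]benzaldehyde | CC(C)=CCOc1ccc(C=O)cc1
F7 | step 11 | 1-ethenyl-4-[(3-methylbut-2-en-1-yl)oxy]benzene | C=Cc1ccc(OCC=C(C)C)cc1
F8 | step 11 | (2S,4S)-4-methoxy-8-(3-methylbut-2-en-1-yl)-2-{4-[(3-methylbut-2-en-1-yl)oxy]phenyl}-5,7-bis(triisopropylsilyloxy)chromane | CC(C)=CCOc1ccc([C@@H]2C[C@H](OC)c3c(O[Si](C(C)C)(C(C)C)C(C)C)cc(O[Si](C(C)C)(C(C)C)C(C)C)c(CC=C(C)C)c3O2)cc1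
F9 | step 11 | (2S)-8-(3-methylbut-2-en-1-yl)-2-{4-[(3-methylbut-2-en-1-yl)oxy]phenyl}-5,7-bis(triisopropylsilyloxy)chroman-4-ol (C4 epimers) | CC(C)=CCOc1ccc([C@@H]2CC(O)c3c(O[Si](C(C)C)(C(C)C)C(C)C)cc(O[Si](C(C)C)(C(C)C)C(C)C)c(CC=C(C)C)c3O2)cc1
F10 | step 12 | 5,7-dihydroxy-8-(3-methylbut-2-en-1-yl)-4H-chromen-4-one | O=c1ccoc2c(CC=C(C)C)c(O)cc(O)c12
A1 | alternative 1 | (2S,4R)-5,7-bis(methoxymethoxy)-8-(3-methylbut-2-en-1-yl)-2-{4-[(3-methylbut-2-en-1-yl)oxy]phenyl}chroman-4-ol | CC(C)=CCOc1ccc([C@@H]2C[C@@H](O)c3c(OCOC)cc(OCOC)c(CC=C(C)C)c3O2)cc1
A2 | alternative 1 | (1R,3S)-1-[2-bromo-4,6-bis(methoxymethoxy)-3-(3-methylbut-2-en-1-yl)phenyl]-3-{4-[(3-methylbut-2-en-1-yl)oxy]phenyl}propane-1,3-diol | CC(C)=CCOc1ccc([C@@H](O)C[C@@H](O)c2c(OCOC)cc(OCOC)c(CC=C(C)C)c2Br)cc1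
A3 | alternative 2 | (2S)-5,7-bis(tert-butyldimethylsilyloxy)-8-(3-methylbut-2-en-1-yl)-2-{4-[(3-methylbut-2-en-1-yl)oxy]phenyl}chroman-4-one | CC(C)=CCOc1ccc([C@@H]2CC(=O)c3c(O[Si](C)(C)C(C)(C)C)cc(O[Si](C)(C)C(C)(C)C)c(CC=C(C)C)c3O2)cc1
A4 | alternative 2 | 1-[4,6-bis(tert-butyldimethylsilyloxy)-3-(3-methylbut-2-en-1-yl)-2-({4-[(3-methylbut-2-en-1-yl)oxy]phenyl}methoxy)phenyl]-2-diazoethan-1-one | [N-]=[N+]=CC(=O)c1c(O[Si](C)(C)C(C)(C)C)cc(O[Si](C)(C)C(C)(C)C)c(CC=C(C)C)c1OCc1ccc(OCC=C(C)C)cc1
A5 | alternative 3 | (2S,4S)-5,7-bis(tert-butyldimethylsilyloxy)-4-methoxy-8-(3-methylbut-2-en-1-yl)-2-{4-[(3-methylbut-2-en-1-yl)oxy]phenyl}chromane | CC(C)=CCOc1ccc([C@@H]2C[C@H](OC)c3c(O[Si](C)(C)C(C)(C)C)cc(O[Si](C)(C)C(C)(C)C)c(CC=C(C)C)c3O2)cc1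
A6 | alternative 3 | 4,6-bis(tert-butyldimethylsilyloxy)-2-hydroxy-3-(3-methylbut-2-en-1-yl)benzaldehyde | O=Cc1c(O)c(CC=C(C)C)c(O[Si](C)(C)C(C)(C)C)cc1O[Si](C)(C)C(C)(C)C
A7 | alternative 3 | 1-ethenyl-4-[(3-methylbut-2-en-1-yl)oxy]benzene | C=Cc1ccc(OCC=C(C)C)cc1
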